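**Retrosynthetic overview**
- Feature: in ring A the carbons C8a (bearing O1), C5 and C7 all lie ortho or para to C4a, which carries the C4 carbonyl, so all three ring-A C–O bonds can be made by SNAr on a 2,4,6-trifluorobenzoyl unit.
- The 4'-OH is released last from a benzyl ether; before that the three sulfates are put on 4'-O-benzylquercetin, whose 5-OH is held back by its hydrogen bond to C4=O.
- C5–O and C7–O come from double SNAr of 4-methoxybenzyl (PMB) alkoxide on a 5,7-difluoroflavonol ether, followed by acid removal of PMB and MOM groups.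
- Ring C is the only ring built (rings A and B are bought): O1–C8a is closed by intramolecular SNAr of the enolate oxygen of a 2-alkoxy-1-aryl-3-(2,4,6-trifluorophenyl)propane-1,3-dione.
- The diketone comes from C-acylation of an α-(methoxymethoxy) aryl ketone with 2,4,6-trifluorobenzoyl chloride (C3–C4); the ketone comes from MOMOCH2Li addition to the protected aldehyde (C2–C3) and oxidation.

Key step: step 5

Assumption 1: the target has no stereocentre or stereogenic double bond, so no stereocontrol is needed; the one carbinol centre made on the way (compound 5) is racemic and is removed by oxidation.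
Assumption 2: sulfate monoesters are drawn, like the target, as free hydrogen sulfates; they would be handled as sodium or ammonium salts, the acid form being released only at the end on a cold H+-form resin, and counter-ions are left out of the equations.

**Step 1**
Reactants: 1 4-(benzyloxy)-3-hydroxybenzaldehyde
Product: 2 4-(benzyloxy)-3-(methoxymethoxy)benzaldehyde
Conditions: MOMCl (1.5 equiv), i-Pr2NEt (2 equiv), CH2Cl2, 0 °C → rt
Reagents that add atoms: chloromethyl methyl ether, COCCl
Why: Williamson-type O-alkylation of the phenol by the reactive α-chloro ether under amine base should proceed cleanly, the aldehyde and the benzyl ether being inert.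

**Step 2**
Reactants: 2 4-(benzyloxy)-3-(methoxymethoxy)benzaldehyde; 3 tributyl[(methoxymethoxy)methyl]stannane
Product: 5 rac-1-[4-(benzyloxy)-3-(methoxymethoxy)phenyl]-2-(methoxymethoxy)ethan-1-ol, via [(methoxymethoxy)methyl]lithium 4 (not isolated)
Conditions: 3 (1.3 equiv), n-BuLi (1.2 equiv), THF, −78 °C; then 2, −78 °C; H2O
Reagents that add atoms: none
Why: Tin–lithium exchange gives the α-alkoxymethyllithium, which should add 1,2 to the aldehyde; the carbinol centre forms as a racemate and is erased in step 3.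

**Step 3**
Reactants: 5 rac-1-[4-(benzyloxy)-3-(methoxymethoxy)phenyl]-2-(methoxymethoxy)ethan-1-ol
Product: 6 1-[4-(benzyloxy)-3-(methoxymethoxy)phenyl]-2-(methoxymethoxy)ethan-1-one
Conditions: Dess–Martin periodinane (1.3 equiv), CH2Cl2, rt
Reagents that add atoms: none
Why: Dess–Martin oxidation of a secondary benzylic alcohol to the aryl ketone runs under near-neutral conditions that should leave the MOM and benzyl ethers intact.

**Step 4**
Reactants: 6 1-[4-(benzyloxy)-3-(methoxymethoxy)phenyl]-2-(methoxymethoxy)ethan-1-one; 7 2,4,6-trifluorobenzoyl chloride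
Product: 9 1-[4-(benzyloxy)-3-(methoxymethoxy)phenyl]-2-(methoxymethoxy)-3-(2,4,6-trifluorophenyl)propane-1,3-dione, via lithium Z-enolate 8 (not isolated)
Conditions: LiHMDS (2.2 equiv), THF, −78 °C; then 7 (1.1 equiv), −78 → −40 °C; AcOH quench
Reagents that add atoms: none
Why: Claisen-type C-acylation of the chelated lithium enolate by the acid chloride should give the 1,3-diketone, the second equivalent of base holding the more acidic product as its lithium diketonate (no proton transfer to unreacted enolate, no bis-acylation) until the cold acetic acid quench.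

**Step 5**
Reactants: 9 1-[4-(benzyloxy)-3-(methoxymethoxy)phenyl]-2-(methoxymethoxy)-3-(2,4,6-trifluorophenyl)propane-1,3-dione
Product: 10 2-[4-(benzyloxy)-3-(methoxymethoxy)phenyl]-5,7-difluoro-3-(methoxymethoxy)-4H-chromen-4-one
Conditions: K2CO3 (2 equiv), dry DMF (0.02 M), 50 °C
Reagents that add atoms: none
Why: Carbonate deprotonates C2 of the diketone, the enolate oxygen on the B-ring side adds to one of the two equivalent ortho C–F carbons of the trifluorophenyl ring to give an anionic σ-adduct stabilised by the aryl ketone (the future C4=O), and loss of fluoride forms O1–C8a. The closest known reaction type is the base-mediated cyclisation of 1-(2-fluoroaryl)-1,3-diketones to chromones and flavones, the oxygen counterpart of the fluoroquinolone ring closure. Ring C closes as a six-membered ring by 6-exo-trig addition at C8a (the C8a=C8 bond lies outside the new ring) followed by elimination, that is an addition–elimination SNAr. No stereocentre is formed, and the enolisable C2 of 9 becomes the sp2 carbon C3. The step needs O- over C-arylation and intra- over intermolecular substitution: carbon attack would require a four-membered ring and the para fluorine cannot be reached from within the molecule, while dilution and a weak, non-nucleophilic base should hold back intermolecular attack at C–F and retro-Claisen cleavage. The fluorines left at C5 and C7 remain ortho and para to C4=O and are set up for step 6.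

**Step 6**
Reactants: 10 2-[4-(benzyloxy)-3-(methoxymethoxy)phenyl]-5,7-difluoro-3-(methoxymethoxy)-4H-chromen-4-one; 11 4-methoxybenzyl alcohol
Product: 14 2-[4-(benzyloxy)-3-(methoxymethoxy)phenyl]-5,7-bis[(4-methoxybenzyl)oxy]-3-(methoxymethoxy)-4H-chromen-4-one, via sodium (4-methoxyphenyl)methanolate 12 (not isolated), via 5-fluoro-7-PMB-oxy monoether 13 (not isolated)
Conditions: 11 (4 equiv), NaH (3.5 equiv), THF, 0 °C; then 10, THF/DMF, 0 → 60 °C
Reagents that add atoms: none
Why: Alkoxide SNAr (addition–elimination) at the aryl fluorides para (C7, expected first in the dipolar medium) and ortho (C5) to the C4 ketone should install both ethers, MOM and benzyl groups being base-stable.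

**Step 7**
Reactants: 14 2-[4-(benzyloxy)-3-(methoxymethoxy)phenyl]-5,7-bis[(4-methoxybenzyl)oxy]-3-(methoxymethoxy)-4H-chromen-4-one
Product: 15 2-[4-(benzyloxy)-3-hydroxyphenyl]-3,5,7-trihydroxy-4H-chromen-4-one (4'-O-benzylquercetin)
Conditions: 3 M HCl in MeOH/THF (1:1), 50 °C
Reagents that add atoms: none
Why: Acid solvolysis should cleave the two PMB aryl ethers (SN1, cation trapped by methanol) and the two MOM ethers (acetal exchange), while the unactivated benzyl aryl ether at O4' survives methanolic HCl.

**Step 8**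
Reactants: 15 2-[4-(benzyloxy)-3-hydroxyphenyl]-3,5,7-trihydroxy-4H-chromen-4-one
Product: 16 2-[4-(benzyloxy)-3-(sulfooxy)phenyl]-5-hydroxy-4-oxo-4H-chromene-3,7-diyl bis(hydrogen sulfate)
Conditions: SO3·NEt3 (6 equiv), Et3N, DMF, 40 °C; Na+ exchange, Sephadex LH-20
Reagents that add atoms: sulfur trioxide–triethylamine complex, CC[N+](CC)(CC)S(=O)(=O)[O-]
Why: O-sulfation with a sulfur trioxide–amine complex should take the 7-, 3'- and 3-hydroxyls, whereas the 5-OH, locked in a six-membered hydrogen bond to C4=O, is the least nucleophilic and reacts only under forcing conditions.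

**Step 9**
Reactants: 16 2-[4-(benzyloxy)-3-(sulfooxy)phenyl]-5-hydroxy-4-oxo-4H-chromene-3,7-diyl bis(hydrogen sulfate)
Product: 17 quercetin 3,3',7-trissulfate [5-hydroxy-2-[4-hydroxy-3-(sulfooxy)phenyl]-4-oxo-4H-chromene-3,7-diyl bis(hydrogen sulfate)]
Conditions: H2 (1 atm), 10% Pd/C, MeOH/H2O, rt (sodium salt); then Dowex 50W (H+), 0 °C, freeze-dry
Reagents that add atoms: none
Why: Catalytic hydrogenolysis should cleave the benzyl aryl ether while aryl sulfate monoesters and the flavonol C2=C3 bond are not reduced under these mild conditions.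

**Compound list**
1 | 4-(benzyloxy)-3-hydroxybenzaldehyde | O=Cc1ccc(OCc2ccccc2)c(O)c1 | starting material
2 | 4-(benzyloxy)-3-(methoxymethoxy)benzaldehyde | COCOc1cc(C=O)ccc1OCc1ccccc1 | intermediate
3 | tributyl[(methoxymethoxy)methyl]stannane | CCCC[Sn](CCCC)(CCCC)COCOC | starting material
4 | [(methoxymethoxy)methyl]lithium | [Li]COCOC | intermediate
5 | rac-1-[4-(benzyloxy)-3-(methoxymethoxy)phenyl]-2-(methoxymethoxy)ethan-1-ol (racemate) | COCOCC(O)c1ccc(OCc2ccccc2)c(OCOC)c1 | intermediate
6 | 1-[4-(benzyloxy)-3-(methoxymethoxy)phenyl]-2-(methoxymethoxy)ethan-1-one | COCOCC(=O)c1ccc(OCc2ccccc2)c(OCOC)c1 | intermediate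
7 | 2,4,6-trifluorobenzoyl chloride | O=C(Cl)c1c(F)cc(F)cc1F | starting material
8 | lithium (Z)-1-[4-(benzyloxy)-3-(methoxymethoxy)phenyl]-2-(methoxymethoxy)ethen-1-olate | COCO/C=C(\O[Li])c1ccc(OCc2ccccc2)c(OCOC)c1 | intermediate
9 | 1-[4-(benzyloxy)-3-(methoxymethoxy)phenyl]-2-(methoxymethoxy)-3-(2,4,6-trifluorophenyl)propane-1,3-dione (enolisable at C2, no fixed configuration) | COCOC(C(=O)c1c(F)cc(F)cc1F)C(=O)c1ccc(OCc2ccccc2)c(OCOC)c1 | intermediate
10 | 2-[4-(benzyloxy)-3-(methoxymethoxy)phenyl]-5,7-difluoro-3-(methoxymethoxy)-4H-chromen-4-one | O=c1c(OCOC)c(-c2ccc(OCc3ccccc3)c(OCOC)c2)oc2cc(F)cc(F)c12 | intermediate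
11 | 4-methoxybenzyl alcohol | COc1ccc(CO)cc1 | starting material
12 | sodium (4-methoxyphenyl)methanolate | COc1ccc(C[O-])cc1.[Na+] | intermediate
13 | 2-[4-(benzyloxy)-3-(methoxymethoxy)phenyl]-5-fluoro-7-[(4-methoxybenzyl)oxy]-3-(methoxymethoxy)-4H-chromen-4-one | O=c1c(OCOC)c(-c2ccc(OCc3ccccc3)c(OCOC)c2)oc2cc(OCc3ccc(OC)cc3)cc(F)c12 | intermediate
14 | 2-[4-(benzyloxy)-3-(methoxymethoxy)phenyl]-5,7-bis[(4-methoxybenzyl)oxy]-3-(methoxymethoxy)-4H-chromen-4-one | O=c1c(OCOC)c(-c2ccc(OCc3ccccc3)c(OCOC)c2)oc2cc(OCc3ccc(OC)cc3)cc(OCc3ccc(OC)cc3)c12 | intermediate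
15 | 2-[4-(benzyloxy)-3-hydroxyphenyl]-3,5,7-trihydroxy-4H-chromen-4-one | O=c1c(O)c(-c2ccc(OCc3ccccc3)c(O)c2)oc2cc(O)cc(O)c12 | intermediate
16 | 2-[4-(benzyloxy)-3-(sulfooxy)phenyl]-5-hydroxy-4-oxo-4H-chromene-3,7-diyl bis(hydrogen sulfate) | O=c1c(OS(=O)(=O)O)c(-c2ccc(OCc3ccccc3)c(OS(=O)(=O)O)c2)oc2cc(OS(=O)(=O)O)cc(O)c12 | intermediate
17 | quercetin 3,3',7-trissulfate | O=c1c(OS(=O)(=O)O)c(-c2ccc(O)c(OS(=O)(=O)O)c2)oc2cc(OS(=O)(=O)O)cc(O)c12 | target

Total step count: 9. Longest linear sequence: 9 steps (1 → 17); compounds 3, 7 and 11 are bought and enter directly.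

**Steps most likely to fail**

Step 6. The reaction may stall after the first displacement, because the new alkoxy group feeds electron density into C4=O and deactivates the remaining C–F. At the temperature then needed, the alkoxide may add at C2 and open the pyranone ring. The fallback sets out from 10 and replaces the second protected alkoxide by a hydroxide surrogate. One equivalent of 12 at 0 °C should stop at the monoether 13, which is isolated. (E)-Benzaldoxime with Cs2CO3 in DMSO at 60–80 °C, an α-effect nucleophile, should then displace the C5 fluoride to give 2-[4-(benzyloxy)-3-(methoxymethoxy)phenyl]-5-{[(E)-benzylideneamino]oxy}-7-[(4-methoxybenzyl)oxy]-3-(methoxymethoxy)-4H-chromen-4-one F1. Under the base this fragments, with loss of benzonitrile, to 2-[4-(benzyloxy)-3-(methoxymethoxy)phenyl]-5-hydroxy-7-[(4-methoxybenzyl)oxy]-3-(methoxymethoxy)-4H-chromen-4-one F2. Treating F2 under the conditions of step 7 returns the route at 15.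

Step 8. Sulfation may be incomplete at the hindered enolic 3-OH or may run on to the 5-OH, giving anionic mixtures that are hard to separate, and sulfate may be lost by hydrolysis during isolation. The fallback sets out from 15 and installs the sulfates as neutral protected diesters. 2,2,2-Trichloroethyl chlorosulfate with Et3N and DMAP in THF should give 2-[4-(benzyloxy)-3-{[(2,2,2-trichloroethoxy)sulfonyl]oxy}phenyl]-5-hydroxy-3,7-bis{[(2,2,2-trichloroethoxy)sulfonyl]oxy}-4H-chromen-4-one F3. This can be purified on silica, so under- and over-sulfated material is removed. Reductive removal of the trichloroethyl groups with zinc and ammonium formate in methanol returns the route at 16.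

Step 5. The doubly ortho-fluorinated aroyl group is twisted out of conjugation, so ring closure may be slow. On heating, the 2-alkoxy-1,3-diketone may suffer retro-Claisen cleavage or intermolecular displacement of the para fluorine. The fallback sets out from aldehyde 2 and gives up the SNAr closure; O1 then comes from a phloroglucinol phenol. Claisen–Schmidt condensation of 2 with commercial 2'-hydroxy-4',6'-bis(methoxymethoxy)acetophenone (KOH, EtOH) should give (E)-3-[4-(benzyloxy)-3-(methoxymethoxy)phenyl]-1-[2-hydroxy-4,6-bis(methoxymethoxy)phenyl]prop-2-en-1-one F4. Algar–Flynn–Oyamada oxidation (H2O2, NaOH, MeOH, 0 °C, kept cold to disfavour the aurone pathway) should give 2-[4-(benzyloxy)-3-(methoxymethoxy)phenyl]-3-hydroxy-5,7-bis(methoxymethoxy)-4H-chromen-4-one F5. Methanolic HCl as in step 7 removes the three MOM groups and returns the route at 15.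

**Further compounds**
F1 | step 6 | 2-[4-(benzyloxy)-3-(methoxymethoxy)phenyl]-5-{[(E)-benzylideneamino]oxy}-7-[(4-methoxybenzyl)oxy]-3-(methoxymethoxy)-4H-chromen-4-one | O=c1c(OCOC)c(-c2ccc(OCc3ccccc3)c(OCOC)c2)oc2cc(OCc3ccc(OC)cc3)cc(O/N=C/c3ccccc3)c12
F2 | step 6 | 2-[4-(benzyloxy)-3-(methoxymethoxy)phenyl]-5-hydroxy-7-[(4-methoxybenzyl)oxy]-3-(methoxymethoxy)-4H-chromen-4-one | O=c1c(OCOC)c(-c2ccc(OCc3ccccc3)c(OCOC)c2)oc2cc(OCc3ccc(OC)cc3)cc(O)c12
F3 | step 8 | 2-[4-(benzyloxy)-3-{[(2,2,2-trichloroethoxy)sulfonyl]oxy}phenyl]-5-hydroxy-3,7-bis{[(2,2,2-trichloroethoxy)sulfonyl]oxy}-4H-chromen-4-one | O=c1c(OS(=O)(=O)OCC(Cl)(Cl)Cl)c(-c2ccc(OCc3ccccc3)c(OS(=O)(=O)OCC(Cl)(Cl)Cl)c2)oc2cc(OS(=O)(=O)OCC(Cl)(Cl)Cl)cc(O)c12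
F4 | step 5 | (E)-3-[4-(benzyloxy)-3-(methoxymethoxy)phenyl]-1-[2-hydroxy-4,6-bis(methoxymethoxy)phenyl]prop-2-en-1-one | COCOc1cc(O)c(C(=O)/C=C/c2ccc(OCc3ccccc3)c(OCOC)c2)c(OCOC)c1
F5 | step 5 | 2-[4-(benzyloxy)-3-(methoxymethoxy)phenyl]-3-hydroxy-5,7-bis(methoxymethoxy)-4H-chromen-4-one | O=c1c(O)c(-c2ccc(OCc3ccccc3)c(OCOC)c2)oc2cc(OCOC)cc(OCOC)c12
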